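**Retrosynthetic overview**

- Botryotin F ⇐ its 3-ketone (bulky hydride gives the axial 3-OH) ⇐ a tetracyclic enone acid, by one dissolving-metal step that hydroxymethylates C4, sets H-5 and reduces the C14 ketone.
- Ring A ⇐ intramolecular aldol condensation of a 3-oxopentyl chain on C10 onto the C5 ketone.
- Key step: the C12–C13 bond (ring D, the bicyclo[3.2.1]octene) by ketyl radical 1,6-cyclization of a side-chain α-keto ester onto a cross-conjugated dienedione with SmI2; the dienolate is trapped with MeI (C10 quaternary centre, C9=C11 alkene).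
- Dienedione ⇐ Hajos–Parrish-type enone (ring B annulated onto cyclopentane-1,3-dione, which is ring C), C10 alkylation and quinone dehydrogenation; side chain from ethyl glyoxylate and an acetaldehyde enol silane.
- Ring order: C (the dione) → B → D → A.

Convention used: ring A = C1–C5, C10; ring B = C5–C10; ring C = C8, C9, C11, C12, C14; ring D = C8, C14, C12, C13, C16, C15; C17 = carboxyl on C13, C18 = CH2OH and C19 = CH3 on C4, C20 = CH3 on C10; α = face of H-5 and of the C15–C16–C13 bridge, β = face of C20 and C14. Compounds 6–13 are carried as mixtures of epimers at the side-chain carbinol carbon, which is oxidised in step 6.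

**Step 1**
Reactants: 1 ethyl glyoxylate; 2 trimethyl(vinyloxy)silane; 3 cyclopentane-1,3-dione
Product: 6 ethyl 4-(2,5-dioxocyclopentyl)-2-hydroxybutanoate (racemic), via silyl aldol aldehyde 4 (not isolated), via silyl ether dione 5 (not isolated)
Conditions: Sc(OTf)3 (5 mol%), CH2Cl2, −78 °C; then 3, Hantzsch ester (1.1 equiv), L-proline (20 mol%), EtOH, 25 °C; then 1 M HCl, 0 °C
Reagents that add atoms: none
Why: Mukaiyama aldol of the acetaldehyde enol silane with the very electrophilic glyoxylate, then organocatalytic three-component reductive alkylation (Knoevenagel condensation and Hantzsch-ester transfer hydrogenation) gives clean C-monoalkylation of the dione; the carbinol centre needs no control because it is oxidised later.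

**Step 2**
Reactants: 6 ethyl 4-(2,5-dioxocyclopentyl)-2-hydroxybutanoate; 7 but-3-en-2-one
Product: 9 ethyl 2-hydroxy-4-[(7aS)-1,5-dioxo-2,3,5,6,7,7a-hexahydro-1H-inden-7a-yl]butanoate (rings B and C; C8 quaternary), via triketone 8 (not isolated)
Conditions: Et3N (0.1 equiv), MeCN, 25 °C; then L-proline (0.5 equiv), 1 M HClO4 (0.25 equiv), MeCN, 80 °C
Reagents that add atoms: none
Why: Michael addition followed by the Hajos–Parrish (Eder–Sauer–Wiechert) proline enamine aldol condensation; L-proline differentiates the two enantiotopic ring carbonyls and sets the quaternary carbon C8 in the (7aS) sense, as in the parent methyl series.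

**Step 3**
Reactants: 10 pent-1-en-3-one
Product: 11 2-(2-bromoethyl)-2-ethyl-1,3-dioxolane
Conditions: HBr (g), ethylene glycol, CH2Cl2, 0 → 25 °C
Reagents that add atoms: hydrogen bromide, Br; ethylene glycol, OCCO
Why: conjugate hydrobromination of the enone followed by acid-catalysed ketalization gives the masked 3-oxopentyl electrophile; no stereocentre is formed.

**Step 4**
Reactants: 9 bicyclic enone; 11 2-(2-bromoethyl)-2-ethyl-1,3-dioxolane
Product: 12 ethyl 4-{(7aS)-4-[2-(2-ethyl-1,3-dioxolan-2-yl)ethyl]-1,5-dioxo-2,3,5,6,7,7a-hexahydro-1H-inden-7a-yl}-2-hydroxybutanoate (C10-alkylated enone)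
Conditions: KOtBu (2.1 equiv), NaI (0.1 equiv), tBuOH/THF, 0 → 25 °C
Reagents that add atoms: none
Why: α-alkylation of the thermodynamic extended dienolate at C10 followed by reconjugation (classical alkylation of Hajos–Parrish-type enones); the second equivalent of base is carried by the free hydroxyl, and no stereocentre is formed.

**Step 5**
Reactants: 12 C10-alkylated enone
Product: 13 ethyl 4-{(7aS)-4-[2-(2-ethyl-1,3-dioxolan-2-yl)ethyl]-1,5-dioxo-5,6,7,7a-tetrahydro-1H-inden-7a-yl}-2-hydroxybutanoate (dienedione O=C14–C12=C11–C9=C10–C5=O)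
Conditions: chloranil (1.3 equiv), tBuOH, reflux
Reagents that add atoms: none
Why: quinone dehydrogenation through the extended dienol, the reaction type that turns 4-en-3-one steroids into 4,6-dien-3-ones; the C11–C12 pair is the only one that is both allylic to the dienol and α to the C14 carbonyl.

**Step 6**
Reactants: 13 dienedione hydroxy ester
Product: 14 ethyl 4-{4-[2-(2-ethyl-1,3-dioxolan-2-yl)ethyl]-1,5-dioxo-5,6,7,7a-tetrahydro-1H-inden-7a-yl}-2-oxobutanoate (α-keto ester; same geometry at C8, CIP label now 7aR)
Conditions: Dess–Martin periodinane (1.3 equiv), NaHCO3, CH2Cl2, 0 → 25 °C; used at once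
Reagents that add atoms: none
Why: Dess–Martin oxidation of the secondary α-hydroxy ester under buffered neutral conditions leaves the ketal and the dienedione untouched and removes the unresolved carbinol centre.

**Step 7 (key step)**
Reactants: 14 α-keto ester dienedione
Product: 15 tricyclic hydroxy ester (rings B, C, D of the target with C5 and C14 ketones, C9=C11 alkene, 13-OH anti and 13-CO2Et gauche to C14, C10 carrying β-CH3 and the α 2-(2-ethyl-1,3-dioxolan-2-yl)ethyl chain)
Conditions: SmI2 (2.1 equiv), HMPA (8 equiv), THF, −78 °C; then MeI (5 equiv), −78 → 0 °C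
Reagents that add atoms: iodomethane, CI
Why: Proposed new method: divalent samarium reduces the α-keto ester to its ketyl radical, which adds 6-exo to C12 (δ-carbon of the dienone, the only site giving a six-membered ring and a radical delocalised to the C5 oxygen); the tether forces attack on the α face (sets C12), the bulky HMPA-solvated samarium alkoxide lies anti to C14 so the ester becomes axial (sets C13), and the second electron gives a trivalent samarium dienolate that MeI alkylates at C10 on the β face opposite the new bridge (sets C10, places the alkene at C9=C11); the closest known chemistry is SmI2 ketyl–enone cyclization combined with Stork reductive alkylation of enones.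

**Step 8**
Reactants: 15 tricyclic hydroxy ester
Product: 17 tetracyclic enone ester (target skeleton without C18; C3 ketone conjugated to C4=C5 with CH3 on C4; C9=C11; C14 ketone; 13-OH and 13-CO2Et), via diketone 16 (not isolated)
Conditions: 1 M HCl, THF, 25 °C; then pyrrolidine (1.5 equiv), AcOH (1.5 equiv), PhMe, 80 °C
Reagents that add atoms: water, O
Why: ketal hydrolysis then amine-mediated intramolecular aldol condensation (Robinson-type closure of ring A) of the ethyl ketone onto the C5 ketone; strong base is avoided so the C13-hydroxy/C14-keto aldol unit is not cleaved, and C12 is a bridgehead so the C9=C11 alkene cannot move.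

**Step 9**
Reactants: 17 tetracyclic enone ester
Product: 18 tetracyclic enone acid (17 with CO2H on C13)
Conditions: Me3SnOH (5 equiv), ClCH2CH2Cl, 80 °C; cold 1 M HCl work-up
Reagents that add atoms: trimethyltin hydroxide, C[Sn](C)(C)O
Why: neutral ester hydrolysis with trimethyltin hydroxide frees the acid without the alkoxide that would trigger retro-aldol opening of ring D; no stereocentre changes.

**Step 10**
Reactants: 18 tetracyclic enone acid
Product: 19 3-oxo precursor (target with C3 ketone: 4α-CH2OH, 4β-CH3, 5α-H, 14-OH syn to the C9=C11 bridge, 13-OH, 13-CO2H)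
Conditions: LiOH (1.0 equiv), MeOH, 0 °C, evaporate; Li (6 equiv), tBuOH (1 equiv), NH3/THF, −78 °C; isoprene; then CH2O (g), THF, −78 °C; aq NH4Cl
Reagents that add atoms: formaldehyde, C=O
Why: Stork reductive alkylation: the enone radical anion is protonated axially at C5 (trans A/B, 5α-H) and the enolate adds to formaldehyde on the α face opposite the axial C20 methyl (sets C4), while the same dissolving-metal conditions reduce the C14 ketone with the oxyanion on the alkene side, away from the axial C13 carboxylate, so hydrogen enters from the ring D side (the epimer opposite to that expected from hydride attack).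

**Step 11**
Reactants: 19 3-oxo precursor
Product: 20 Botryotin F
Conditions: LiBH(sBu)3 (6 equiv), THF, −78 → 0 °C; 1 M HCl work-up
Reagents that add atoms: none
Why: the bulky trialkylborohydride attacks the hindered 4,4-disubstituted C3 ketone from the equatorial direction and gives the axial 3α-alcohol (Selectride reduction); the excess covers the acidic protons.

**Compound list**

1 | ethyl glyoxylate | O=CC(=O)OCC | starting material
2 | trimethyl(vinyloxy)silane | C=CO[Si](C)(C)C | starting material
3 | cyclopentane-1,3-dione | O=C1CCC(=O)C1 | starting material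
4 | ethyl 4-oxo-2-[(trimethylsilyl)oxy]butanoate (racemic) | CCOC(=O)C(CC=O)O[Si](C)(C)C | intermediate (not isolated)
5 | ethyl 4-(2,5-dioxocyclopentyl)-2-[(trimethylsilyl)oxy]butanoate (racemic) | CCOC(=O)C(CCC1C(=O)CCC1=O)O[Si](C)(C)C | intermediate (not isolated)
6 | ethyl 4-(2,5-dioxocyclopentyl)-2-hydroxybutanoate (racemic) | CCOC(=O)C(O)CCC1C(=O)CCC1=O | intermediate
7 | but-3-en-2-one | C=CC(C)=O | starting material
8 | ethyl 4-[2,5-dioxo-1-(3-oxobutyl)cyclopentyl]-2-hydroxybutanoate | CCOC(=O)C(O)CCC1(CCC(C)=O)C(=O)CCC1=O | intermediate (not isolated)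
9 | ethyl 2-hydroxy-4-[(7aS)-1,5-dioxo-2,3,5,6,7,7a-hexahydro-1H-inden-7a-yl]butanoate | O=C1CCC2=CC(=O)CC[C@]12CCC(O)C(=O)OCC | intermediate
10 | pent-1-en-3-one | C=CC(=O)CC | starting material
11 | 2-(2-bromoethyl)-2-ethyl-1,3-dioxolane | CCC1(CCBr)OCCO1 | intermediate
12 | C10-alkylated bicyclic enone hydroxy ester (7aS) | O=C1CCC2=C(CCC3(CC)OCCO3)C(=O)CC[C@]12CCC(O)C(=O)OCC | intermediate
13 | cross-conjugated dienedione hydroxy ester (7aS) | O=C1C=CC2=C(CCC3(CC)OCCO3)C(=O)CC[C@]12CCC(O)C(=O)OCC | intermediate
14 | dienedione α-keto ester (same geometry at C8) | O=C1C=CC2=C(CCC3(CC)OCCO3)C(=O)CC[C@]12CCC(=O)C(=O)OCC | intermediate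
15 | tricyclic B/C/D hydroxy ester with ketal side chain (C10 β-CH3, C12 and C13 as in the target) | CCC1(OCCO1)CC[C@]2(C)C3=C[C@H]4C(=O)[C@]3(CCC2=O)CC[C@]4(O)C(=O)OCC | intermediate
16 | tricyclic diketone with free 3-oxopentyl chain on C10 | CCC(=O)CC[C@]1(C)C2=C[C@H]3C(=O)[C@]2(CCC1=O)CC[C@]3(O)C(=O)OCC | intermediate (not isolated)
17 | tetracyclic enone ethyl ester (C3 ketone, C4=C5, C9=C11, C14 ketone) | CC=1C(=O)CC[C@]2(C)C3=C[C@H]4C(=O)[C@]3(CCC=12)CC[C@]4(O)C(=O)OCC | intermediate
18 | tetracyclic enone acid | CC=1C(=O)CC[C@]2(C)C3=C[C@H]4C(=O)[C@]3(CCC=12)CC[C@]4(O)C(=O)O | intermediate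
19 | 3-oxo precursor of Botryotin F (4α-CH2OH, 4β-CH3, 5α-H, 14-OH syn to C9=C11) | C[C@@]1(CO)C(=O)CC[C@]2(C)C3=C[C@H]4[C@@H](O)[C@]3(CC[C@@H]12)CC[C@]4(O)C(=O)O | intermediate
20 | Botryotin F | C[C@@]1(CO)[C@H](O)CC[C@]2(C)C3=C[C@H]4[C@@H](O)[C@]3(CC[C@@H]12)CC[C@]4(O)C(=O)O | target

**Step count and risks**

Total step count: 11. Longest linear sequence: 10 steps (steps 1, 2 and 4–11); step 3 is a one-step side branch.

Most likely to fail, first: step 7. The ketyl may close a pinacol bond to C14 or attack C9 (5-exo), and the samarium dienolate may be protonated instead of methylated. Fallback: set out from 14 and separate the events. Generate the ketyl without a templating metal by photoredox proton-coupled electron transfer ([Ir(ppy)2(dtbbpy)]PF6, Hantzsch ester, blue light, MeCN), which gives after tautomerization the C10–H tricyclic enone ester F1. Mask its tertiary alcohol (TMSOTf, 2,6-lutidine, CH2Cl2, −78 °C) as the trimethylsilyl ether of the C10–H tricyclic enone ester F2. Install the methyl group by classical deconjugative dienolate alkylation (KOtBu, MeI, tBuOH/THF, 0 °C), which is safe because the silyl ether blocks retro-aldol opening, to reach the 13-O-trimethylsilyl ether of 15 F3. The acid stage of step 8 removes the silyl ether and the ketal together, so the route is rejoined at 16.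

Second: step 10. The C14 ketone may be reduced to the wrong epimer, or the enolate may be over-reduced when three events share one pot. Fallback: set out from 18 and reduce C14 first by intramolecular hydride delivery from the axial carboxyl group (Me4NBH(OAc)3, AcOH/MeCN, −20 °C; the acyloxyborohydride can only reach C14 from the ring D side), giving the 14-hydroxy enone acid F5. Then run the lithium–ammonia reduction and formaldehyde trapping on F5 with the enone as the only reducible group; the route is rejoined at 19.

Third: step 5. Chloranil may react sluggishly next to the C14 carbonyl or dehydrogenate ring B. Fallback: set out from 12 and use the selenoxide route. Acid-catalysed α-selenenylation of the saturated C14 ketone (PhSeCl, anhydrous EtOAc, 25 °C; the enone is much slower) gives the 12-phenylselanyl derivative of 12 F4. Oxidation (H2O2, pyridine, CH2Cl2, 0 °C) and syn-elimination toward C11 deliver 13.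

**Further compounds**

F1 | step 7 | C10–H tricyclic enone ester (15 without the C10 methyl; C9=C10 conjugated to the C5 ketone) | CCC1(OCCO1)CCC2=C3C[C@H]4C(=O)[C@]3(CCC2=O)CC[C@]4(O)C(=O)OCC
F2 | step 7 | trimethylsilyl ether of the C10–H tricyclic enone ester | CCC1(OCCO1)CCC2=C3C[C@H]4C(=O)[C@]3(CCC2=O)CC[C@]4(O[Si](C)(C)C)C(=O)OCC
F3 | step 7 | 13-O-trimethylsilyl ether of 15 | CCC1(OCCO1)CC[C@]2(C)C3=C[C@H]4C(=O)[C@]3(CCC2=O)CC[C@]4(O[Si](C)(C)C)C(=O)OCC
F4 | step 5 | 12-phenylselanyl derivative of 12 | O=C1C([Se]c3ccccc3)CC2=C(CCC4(CC)OCCO4)C(=O)CC[C@]12CCC(O)C(=O)OCC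
F5 | step 10 | 14-hydroxy enone acid (18 with C14 reduced, OH syn to C9=C11) | CC=1C(=O)CC[C@]2(C)C3=C[C@H]4[C@@H](O)[C@]3(CCC=12)CC[C@]4(O)C(=O)O
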